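**Plan**

- Retrosynthesis removes the two MOM acetals on O3 and O4' last. Before that, the two aryl–CH2 bonds C6–C1'' and C8–C1''' are cut in one operation, which returns both prenyl groups to oxygen as 1,1-dimethylallyl ethers on O5 and O7.
- The feature that allows this lies in ring A: C6 and C8 are its only CH carbons, and each sits ortho to a phenolic oxygen (C6 to O5 and O7, C8 to O7). Each aryl–prenyl bond is therefore the product of an ortho [3,3] shift from oxygen to carbon.
- The two tertiary allyl ethers come from the 5,7-diol by tert-propargylation and semi-hydrogenation. The diol comes from a 5,7-di-O-benzyl flavonol whose O3 and O4' carry MOM groups.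
- Forward: rings A and B are bought as acetophenone 1 and aldehyde 2 and joined by a Claisen–Schmidt condensation. Ring C, the only ring made, closes in an Algar–Flynn–Oyamada oxidation. Protecting-group changes, ether formation, the double rearrangement and deprotection follow in one linear chain.
- Stereochemistry: the target has no stereocentre and both prenyl alkenes carry geminal methyl groups. The only stereocentres on the way (C2 and C3 of a dihydroflavonol) are oxidised away in the same flask.

Key step: step 7

Remark: compounds 1 and 2 are taken as catalogue materials (each is otherwise one alkylation away from 2,4,6-trihydroxyacetophenone or 4-hydroxybenzaldehyde).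

**Route**

Step 1
Reactants: 1 1-[2,4-bis(benzyloxy)-6-hydroxyphenyl]ethanone; 2 4-(methoxymethoxy)benzaldehyde
Product: 3 (E)-1-[2,4-bis(benzyloxy)-6-hydroxyphenyl]-3-[4-(methoxymethoxy)phenyl]prop-2-en-1-one
Conditions: 50% aq KOH, EtOH/THF, rt
Reagents that add atoms: none
Why: Claisen–Schmidt condensation, in which the potassium enolate of the methyl ketone adds to the non-enolisable aldehyde and E1cB loss of water gives the conjugated E-enone, the benzyl and MOM ethers being inert to base.

Step 2
Reactants: 3 the 2'-hydroxychalcone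
Product: 5 5,7-bis(benzyloxy)-3-hydroxy-2-[4-(methoxymethoxy)phenyl]-4H-chromen-4-one, via trans-dihydroflavonol 4 (not isolated)
Conditions: 30% aq H2O2, 2 M aq NaOH, MeOH/THF, 0 °C to rt
Reagents that add atoms: hydrogen peroxide, OO
Why: Algar–Flynn–Oyamada oxidation, in which the 2'-phenoxide adds 6-endo to the enone β-carbon while C-α is hydroxylated by alkaline peroxide to give racemic trans 4 (the diequatorial arrangement), and a second equivalent of peroxide dehydrogenates 4 to the flavonol so that both transient stereocentres are erased.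

Step 3
Reactants: 5 5,7-di-O-benzyl-4'-O-MOM-kaempferol
Product: 6 5,7-bis(benzyloxy)-3-(methoxymethoxy)-2-[4-(methoxymethoxy)phenyl]-4H-chromen-4-one
Conditions: MOMCl, i-Pr2NEt, CH2Cl2, 0 °C to rt
Reagents that add atoms: chloromethyl methyl ether, COCCl
Why: Williamson-type O-alkylation with the α-chloro ether converts the only free hydroxyl, the 3-OH, into its MOM acetal, so that O3 and O4' carry the same acid-labile group while the benzyl ethers stay in place.

Step 4
Reactants: 6 5,7-di-O-benzyl-3,4'-di-O-MOM-kaempferol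
Product: 7 5,7-dihydroxy-3-(methoxymethoxy)-2-[4-(methoxymethoxy)phenyl]-4H-chromen-4-one
Conditions: H2 (1 atm), Pd/C, EtOAc/THF, rt
Reagents that add atoms: none
Why: Catalytic hydrogenolysis cleaves the two benzyl aryl ethers and leaves the MOM acetals and the tetrasubstituted C2=C3 bond of the chromone untouched, which frees exactly the two ring A phenols that are to carry the allyl groups.

Step 5
Reactants: 7 3,4'-di-O-MOM-kaempferol
Product: 9 3-(methoxymethoxy)-2-[4-(methoxymethoxy)phenyl]-5,7-bis(2-methylbut-3-yn-2-yloxy)-4H-chromen-4-one, via 7-O-(1,1-dimethylpropargyl) mono-ether 8 (not isolated)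
Conditions: 3-chloro-3-methylbut-1-yne (5 equiv), DBU (6 equiv), CuCl2·2H2O (5 mol%), MeCN, 0 °C to rt
Reagents that add atoms: 3-chloro-3-methylbut-1-yne, C#CC(C)(C)Cl
Why: CuCl2-catalysed propargylic etherification of phenols, in which metalation of the terminal alkyne lets chloride ionise to an allenylidene-type cation that a phenoxide captures only at the tertiary carbon, so the ether regiochemistry is fixed by the mechanism, the acidic 7-OH reacting first to give 8 before the hydrogen-bonded 5-OH is driven over by the excess of chloride and base.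

Step 6
Reactants: 9 3,4'-di-O-MOM-5,7-bis-O-(1,1-dimethylpropargyl)kaempferol
Product: 10 3-(methoxymethoxy)-2-[4-(methoxymethoxy)phenyl]-5,7-bis(2-methylbut-3-en-2-yloxy)-4H-chromen-4-one
Conditions: H2 (1 atm), Pd/CaCO3 poisoned with Pb(OAc)2 (Lindlar catalyst), quinoline, EtOAc, rt
Reagents that add atoms: none
Why: Lindlar semi-hydrogenation reduces the two terminal alkynes to vinyl groups on the poisoned catalyst and is stopped after two equivalents of hydrogen, before the terminal alkenes or the chromone would be reduced.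

Step 7
Reactants: 10 3,4'-di-O-MOM-5,7-bis-O-(1,1-dimethylallyl)kaempferol
Product: 12 5,7-dihydroxy-3-(methoxymethoxy)-2-[4-(methoxymethoxy)phenyl]-6,8-bis(3-methylbut-2-en-1-yl)-4H-chromen-4-one, via 6-prenyl 7-O-(1,1-dimethylallyl) 5-phenol 11 (not isolated)
Conditions: PhNEt2, 130 °C, Ar
Reagents that add atoms: none
Why: Heating should trigger two consecutive concerted [3,3]-sigmatropic shifts, each through a chair-like six-membered transition state in which the terminal CH2 of a 1,1-dimethylallyl group bonds to the ortho ring carbon as the O–C bond breaks, and each is completed by tautomerisation back to the phenol, so the tertiary ethers are delivered as linear prenyl groups at C6 and C8. The closest known reaction type is the aromatic Claisen rearrangement of aryl 1,1-dimethylallyl ethers to ortho-prenylphenols. No ring is closed and no stereocentre is formed. The selectivity needed is positional: the O5 ether has C6 as its only ortho CH (C4a is a ring-fusion carbon), is compressed against the C4 carbonyl and gains the hydrogen bond from the new 5-OH to that carbonyl on migration, so it should move first to give 11, which leaves C8 as the only open ortho position for the O7 ether. The weakly basic amine solvent keeps the medium free of acid, which suppresses ionisation of the tertiary ethers and cyclisation of the ortho-prenyl phenols.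

Step 8
Reactants: 12 3,4'-di-O-MOM-6,8-diprenylkaempferol
Product: 13 6,8-diprenylkaempferol
Conditions: 3 M aq HCl, MeOH, 40 °C
Reagents that add atoms: none
Why: Acid-catalysed acetal exchange with methanol (MOM methanolysis) frees the 3- and 4'-hydroxyls as dimethoxymethane is lost, under conditions mild enough that the ortho-prenyl phenols are not expected to close to dimethylchromans.

**Compound list**

1 | 1-[2,4-bis(benzyloxy)-6-hydroxyphenyl]ethanone | CC(=O)c1c(O)cc(OCc2ccccc2)cc1OCc1ccccc1 | starting material
2 | 4-(methoxymethoxy)benzaldehyde | COCOc1ccc(C=O)cc1 | starting material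
3 | (E)-1-[2,4-bis(benzyloxy)-6-hydroxyphenyl]-3-[4-(methoxymethoxy)phenyl]prop-2-en-1-one | COCOc1ccc(/C=C/C(=O)c2c(O)cc(OCc3ccccc3)cc2OCc2ccccc2)cc1 | intermediate
4 | trans-5,7-bis(benzyloxy)-3-hydroxy-2-[4-(methoxymethoxy)phenyl]chroman-4-one (racemic; the 2R,3R enantiomer is drawn) | O=C1[C@H](O)[C@@H](c2ccc(OCOC)cc2)Oc2cc(OCc3ccccc3)cc(OCc3ccccc3)c21 | intermediate (not isolated)
5 | 5,7-bis(benzyloxy)-3-hydroxy-2-[4-(methoxymethoxy)phenyl]-4H-chromen-4-one | COCOc1ccc(-c2oc3cc(OCc4ccccc4)cc(OCc4ccccc4)c3c(=O)c2O)cc1 | intermediate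
6 | 5,7-bis(benzyloxy)-3-(methoxymethoxy)-2-[4-(methoxymethoxy)phenyl]-4H-chromen-4-one | COCOc1ccc(-c2oc3cc(OCc4ccccc4)cc(OCc4ccccc4)c3c(=O)c2OCOC)cc1 | intermediate
7 | 5,7-dihydroxy-3-(methoxymethoxy)-2-[4-(methoxymethoxy)phenyl]-4H-chromen-4-one (3,4'-di-O-MOM-kaempferol) | COCOc1ccc(-c2oc3cc(O)cc(O)c3c(=O)c2OCOC)cc1 | intermediate
8 | 5-hydroxy-3-(methoxymethoxy)-2-[4-(methoxymethoxy)phenyl]-7-(2-methylbut-3-yn-2-yloxy)-4H-chromen-4-one | C#CC(C)(C)Oc1cc(O)c2c(=O)c(OCOC)c(-c3ccc(OCOC)cc3)oc2c1 | intermediate (not isolated)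
9 | 3-(methoxymethoxy)-2-[4-(methoxymethoxy)phenyl]-5,7-bis(2-methylbut-3-yn-2-yloxy)-4H-chromen-4-one | C#CC(C)(C)Oc1cc(OC(C)(C)C#C)c2c(=O)c(OCOC)c(-c3ccc(OCOC)cc3)oc2c1 | intermediate
10 | 3-(methoxymethoxy)-2-[4-(methoxymethoxy)phenyl]-5,7-bis(2-methylbut-3-en-2-yloxy)-4H-chromen-4-one | C=CC(C)(C)Oc1cc(OC(C)(C)C=C)c2c(=O)c(OCOC)c(-c3ccc(OCOC)cc3)oc2c1 | intermediate
11 | 5-hydroxy-3-(methoxymethoxy)-2-[4-(methoxymethoxy)phenyl]-6-(3-methylbut-2-en-1-yl)-7-(2-methylbut-3-en-2-yloxy)-4H-chromen-4-one | C=CC(C)(C)Oc1cc2oc(-c3ccc(OCOC)cc3)c(OCOC)c(=O)c2c(O)c1CC=C(C)C | intermediate (not isolated)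
12 | 5,7-dihydroxy-3-(methoxymethoxy)-2-[4-(methoxymethoxy)phenyl]-6,8-bis(3-methylbut-2-en-1-yl)-4H-chromen-4-one | CC(C)=CCc1c(O)c(CC=C(C)C)c2oc(-c3ccc(OCOC)cc3)c(OCOC)c(=O)c2c1O | intermediate
13 | 6,8-diprenylkaempferol, 3,5,7-trihydroxy-2-(4-hydroxyphenyl)-6,8-bis(3-methylbut-2-en-1-yl)-4H-chromen-4-one | CC(C)=CCc1c(O)c(CC=C(C)C)c2oc(-c3ccc(O)cc3)c(O)c(=O)c2c1O | target

**Step count**

Total steps: 8. Longest linear sequence: 8 steps (from 1 or 2 to 13).

**Steps most likely to fail**

Step 5. The etherification may stall after O7 has reacted, because the 5-OH is tied into a hydrogen bond to the C4 carbonyl and its phenoxide is a weak, crowded nucleophile towards a tertiary centre. The fallback leaves the route at 8, which is then isolated by running step 5 with one equivalent of the chloride at 0 °C.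
- The 5-OH is alkylated with the primary halide 1-bromo-3-methylbut-2-ene (K2CO3, acetone, reflux), an SN2 reaction that is routine for chelated 5-hydroxyflavones. This gives the 5-O-prenyl 7-O-(1,1-dimethylpropargyl) ether F1.
- Eu(fod)3 in CHCl3 at 60 °C should then induce the domino para-Claisen–Cope rearrangement that carries the prenyl group from O5 to C8, giving the 5-hydroxy-8-prenyl 7-O-(1,1-dimethylpropargyl) ether F2.
- Lindlar semi-hydrogenation of the alkyne gives the 5-hydroxy-8-prenyl 7-O-(1,1-dimethylallyl) ether F3.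
- Heating F3 in PhNEt2 moves the tertiary allyl group to C6, its only free ortho position, and the route is rejoined at 12.

Step 7. The two migrations may occur in the wrong order. If the O7 group moves to C6 first, the O5 group can reach carbon only through a Claisen–Cope sequence that leaves it at C8 as a 1,1-dimethylallyl group. The strained O5 ether may also lose isoprene by elimination instead of rearranging. The fallback sets out from 7.
- Both ring A CH positions, each activated by flanking oxygen substituents, are iodinated with N-iodosuccinimide in DMF at rt to give the 6,8-diiodo-5,7-diol F4.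
- A twofold Stille coupling with tributyl(3-methylbut-2-en-1-yl)stannane (Pd(PPh3)4, DMF, 90 °C) attaches both prenyl groups and returns to the route at 12.

Step 2. The 6'-benzyloxy group twists the enone, so 5-exo attack of the phenoxide at the α-carbon may compete with the 6-endo closure and divert material to an aurone. The fallback sets out from 3.
- NaOAc in refluxing EtOH closes ring C by oxa-Michael addition to give the racemic flavanone F5.
- DDQ in refluxing dioxane dehydrogenates it to the flavone F6.
- Dimethyldioxirane in acetone/CH2Cl2 at 0 °C epoxidises the C2–C3 double bond to the 2,3-epoxide F7.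
- Brief treatment of F7 with catalytic p-TsOH isomerises it to the 3-hydroxyflavone, which rejoins the route at 5.

Further compounds
F1 | step 5 | 3-(methoxymethoxy)-2-[4-(methoxymethoxy)phenyl]-5-(3-methylbut-2-en-1-yloxy)-7-(2-methylbut-3-yn-2-yloxy)-4H-chromen-4-one | C#CC(C)(C)Oc1cc(OCC=C(C)C)c2c(=O)c(OCOC)c(-c3ccc(OCOC)cc3)oc2c1
F2 | step 5 | 5-hydroxy-3-(methoxymethoxy)-2-[4-(methoxymethoxy)phenyl]-8-(3-methylbut-2-en-1-yl)-7-(2-methylbut-3-yn-2-yloxy)-4H-chromen-4-one | C#CC(C)(C)Oc1cc(O)c2c(=O)c(OCOC)c(-c3ccc(OCOC)cc3)oc2c1CC=C(C)C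
F3 | step 5 | 5-hydroxy-3-(methoxymethoxy)-2-[4-(methoxymethoxy)phenyl]-8-(3-methylbut-2-en-1-yl)-7-(2-methylbut-3-en-2-yloxy)-4H-chromen-4-one | C=CC(C)(C)Oc1cc(O)c2c(=O)c(OCOC)c(-c3ccc(OCOC)cc3)oc2c1CC=C(C)C
F4 | step 7 | 5,7-dihydroxy-6,8-diiodo-3-(methoxymethoxy)-2-[4-(methoxymethoxy)phenyl]-4H-chromen-4-one | COCOc1ccc(-c2oc3c(I)c(O)c(I)c(O)c3c(=O)c2OCOC)cc1
F5 | step 2 | 5,7-bis(benzyloxy)-2-[4-(methoxymethoxy)phenyl]chroman-4-one (racemic) | O=C1CC(c2ccc(OCOC)cc2)Oc2cc(OCc3ccccc3)cc(OCc3ccccc3)c21
F6 | step 2 | 5,7-bis(benzyloxy)-2-[4-(methoxymethoxy)phenyl]-4H-chromen-4-one | O=c1cc(-c2ccc(OCOC)cc2)oc2cc(OCc3ccccc3)cc(OCc3ccccc3)c12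
F7 | step 2 | 5,7-bis(benzyloxy)-2,3-epoxy-2-[4-(methoxymethoxy)phenyl]chroman-4-one (racemic; the ring fusion can only be cis) | O=C1c2c(OCc3ccccc3)cc(OCc3ccccc3)cc2OC2(c3ccc(OCOC)cc3)OC12
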